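The target is cut at its methylene bridge into a cyclopentane β-hydroxy aldehyde and an enantiopure acylated cyclohexanetrione, reunited at the end by reductive alkylation. The feature exploited is the cyclopentane ring: with its carbinol methyl, the bridge carbon on the neighbouring CH and the isopropenyl group on the next CH, it holds exactly the ten carbons of limonene. Ring opening of (R)-limonene therefore gives an acyclic 1,6-keto aldehyde with the isopropenyl stereocentre already in place. One amine-catalysed intramolecular aldol then joins the carbinol carbon to the formyl-bearing carbon, closes the five-membered ring and sets its two new stereocentres under control of the existing one.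

Key step: step 2

Assumption: pig liver esterase is taken to hydrolyse the pro-S ester group of 9, the sense expected when the larger substituent of a 2-methylmalonate is a hydrophobic chain of about five carbons; the configuration of 10 is to be confirmed before it is carried on.
Remark: the tri- and tetracarbonyl compounds 13 to 16 are drawn as single enol tautomers; the quaternary ring carbon is configurationally stable in all of them.

Step 1
Reactants: 1 (R)-(+)-limonene
Product: 3 (3R)-6-oxo-3-(prop-1-en-2-yl)heptanal, via secondary ozonide 2 (not isolated)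
Conditions: O3 (ca. 1.0 equiv, Sudan Red 7B end point), CH2Cl2, −78 °C; then PPh3, −78 °C to rt
Reagents that add atoms: ozone, [O-][O+]=O
Why: Alkene ozonolysis with reductive work-up: electrophilic ozone adds faster to the trisubstituted ring alkene than to the 1,1-disubstituted isopropenyl group, so dosing to the dye end point should give ozonide 2, which PPh3 reduces to the keto aldehyde without touching the stereocentre.

Step 2
Reactants: 3 (3R)-6-oxo-3-(prop-1-en-2-yl)heptanal
Product: 6 (1S,2R,5R)-2-hydroxy-2-methyl-5-(prop-1-en-2-yl)cyclopentane-1-carbaldehyde, via proline enamine 4 (not isolated), via cyclised iminium carboxylate 5 (not isolated)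
Conditions: L-proline (20 mol %), DMSO, 20 °C
Reagents that add atoms: none
Why: L-Proline condenses with the unhindered aldehyde of 3 to give E-enamine 4, whose α-carbon adds to the methyl ketone activated by the carboxylic acid, and hydrolysis of iminium 5 releases 6 and the catalyst. The closest known reaction type is the proline-catalysed intramolecular enolexo aldolisation of dicarbonyl compounds with an aldehyde donor and a ketone acceptor. The cyclopentane closes in a 5-(enolexo)-exo-trig mode, the enamine double bond staying outside the new ring. C1 is set by catalyst and substrate together: the acid-directed, hydrogen-bonded enamine transition state of the (S)-catalyst should deliver the ketone to the enamine face that gives 1S, which is also the face that places the iminium carbon trans to the C5 isopropenyl group; C2 follows from the same transition state, in which the acid bridges nitrogen and ketone oxygen so that hydroxyl and formyl end up cis and the methyl trans. The step needs donor/acceptor chemoselectivity, secured by the much faster enamine formation at the aldehyde; it needs diastereoselectivity, backed by the reversibility of aldol and enamine formation, which lets the mixture settle on the hydrogen-bonded isomer with formyl trans to both ring neighbours; and it needs arrest before dehydration, for which the near-neutral catalyst at room temperature without added acid or heat is chosen.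

Step 3
Reactants: 7 dimethyl methylmalonate; 8 prenyl bromide (1-bromo-3-methylbut-2-ene)
Product: 9 dimethyl 2-methyl-2-(3-methylbut-2-en-1-yl)propanedioate
Conditions: NaH, THF, 0 °C to rt
Reagents that add atoms: none
Why: Malonic ester alkylation: the sodium enolate of 7 displaces bromide from the primary allylic halide (SN2 at the unhindered CH2), the fully substituted product cannot react again, and the new quaternary carbon is still prochiral.

Step 4
Reactants: 9 dimethyl 2-methyl-2-(3-methylbut-2-en-1-yl)propanedioate
Product: 10 (2R)-2-(methoxycarbonyl)-2,5-dimethylhex-4-enoic acid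
Conditions: pig liver esterase, phosphate buffer (pH 7.5)/DMSO 9:1, 25 °C, 1 M NaOH by pH-stat; then HCl (pH 2)
Reagents that add atoms: water, O
Why: Enzymatic desymmetrisation of a prochiral 2,2-disubstituted dimethyl malonate: the esterase should hydrolyse one enantiotopic ester (taken as pro-S, with the prenyl chain in the large hydrophobic pocket) and stop at the half-ester because the carboxylate is no substrate, which sets the quaternary stereocentre as R.

Step 5
Reactants: 10 (2R)-2-(methoxycarbonyl)-2,5-dimethylhex-4-enoic acid; 11 5-methylhexane-2,4-dione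
Product: 13 methyl (2R)-2,8-dimethyl-2-(3-methylbut-2-en-1-yl)-3,5,7-trioxononanoate, via acyl imidazole 12 (not isolated)
Conditions: 10, CDI (1.05 equiv), THF, rt; added to 11 (3 equiv)/LDA (6 equiv), THF, −78 to 0 °C; then AcOH
Reagents that add atoms: none
Why: C-Acylation of a β-diketone dianion (Claisen-type condensation): the dilithio dianion of 11, deprotonated at C3 and then at the methyl group and not at the hindered methine, should attack the non-enolisable acyl imidazole through its terminal carbon far faster than the neopentyl-like methyl ester, the excess dianion covering the acidic product and the imidazole N–H, and no bond at the quaternary centre is broken.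

Step 6
Reactants: 13 methyl (2R)-2,8-dimethyl-2-(3-methylbut-2-en-1-yl)-3,5,7-trioxononanoate
Product: 14 (6R)-3,5-dihydroxy-6-methyl-6-(3-methylbut-2-en-1-yl)-2-(2-methylpropanoyl)cyclohexa-2,4-dien-1-one
Conditions: KOtBu (2.5 equiv), THF, 0 to 40 °C; then cold 1 M HCl
Reagents that add atoms: none
Why: Dieckmann condensation: the enolate carbon between the 5- and 7-carbonyl groups attacks the ester in a 6-exo-trig closure, the only ring size open to C-acylation, driven by the strongly stabilised acyl triketone anion and helped by the gem-disubstituted carbon, with non-nucleophilic tert-butoxide avoiding retro-Claisen cleavage; since the acid-derived carbonyl ends up next to the ring CH and the ester-derived one next to the acylated carbon, R in 10 becomes 6R in 14.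

Step 7
Reactants: 6 (1S,2R,5R)-2-hydroxy-2-methyl-5-(prop-1-en-2-yl)cyclopentane-1-carbaldehyde; 14 (6R)-3,5-dihydroxy-6-methyl-6-(3-methylbut-2-en-1-yl)-2-(2-methylpropanoyl)cyclohexa-2,4-dien-1-one
Product: 16 (6R)-3,5-dihydroxy-4-{[(1S,2R,5R)-2-hydroxy-2-methyl-5-(prop-1-en-2-yl)cyclopentyl]methyl}-6-methyl-6-(3-methylbut-2-en-1-yl)-2-(2-methylpropanoyl)cyclohexa-2,4-dien-1-one, via alkylidene triketone 15 (not isolated)
Conditions: L-proline (20 mol %), Hantzsch ester (diethyl 2,6-dimethyl-1,4-dihydropyridine-3,5-dicarboxylate, 1.2 equiv), CH2Cl2, 20 °C
Reagents that add atoms: none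
Why: Three-component reductive alkylation (Knoevenagel condensation followed by Hantzsch ester transfer hydrogenation): the proline iminium of 6 is attacked by C4 of 14, the only unsubstituted enolic ring carbon, loss of the amine gives the electrophilic alkylidene 15, and conjugate hydride transfer turns it into the CH2 bridge; no stereocentre is formed and the cyclopentane C1 stays in its more stable trans arrangement.

Compound list
1 | (R)-(+)-limonene, (4R)-1-methyl-4-(prop-1-en-2-yl)cyclohex-1-ene | CC1=CC[C@@H](CC1)C(C)=C | starting material
2 | secondary ozonide of the ring alkene, (4R)-1-methyl-4-(prop-1-en-2-yl)-7,8,9-trioxabicyclo[4.2.1]nonane, both bridgehead diastereomers | CC12CC[C@H](CC(O1)OO2)C(C)=C | intermediate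
3 | (3R)-6-oxo-3-(prop-1-en-2-yl)heptanal | C=C(C)[C@@H](CC=O)CCC(C)=O | intermediate
4 | E-enamine of 3 with L-proline, (2S)-1-[(1E,3R)-6-oxo-3-(prop-1-en-2-yl)hept-1-en-1-yl]pyrrolidine-2-carboxylic acid | C=C(C)[C@@H](/C=C/N1CCC[C@H]1C(=O)O)CCC(C)=O | intermediate
5 | zwitterionic iminium carboxylate of aldehyde 6 with L-proline, ring configuration as in 6 | C=C(C)[C@@H]1CC[C@@](C)(O)[C@H]1C=[N+]1CCC[C@H]1C(=O)[O-] | intermediate
6 | (1S,2R,5R)-2-hydroxy-2-methyl-5-(prop-1-en-2-yl)cyclopentane-1-carbaldehyde (formyl trans to isopropenyl and to methyl, cis to hydroxyl) | C=C(C)[C@@H]1CC[C@@](C)(O)[C@H]1C=O | intermediate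
7 | dimethyl methylmalonate | COC(=O)C(C)C(=O)OC | starting material
8 | prenyl bromide, 1-bromo-3-methylbut-2-ene | CC(C)=CCBr | starting material
9 | dimethyl 2-methyl-2-(3-methylbut-2-en-1-yl)propanedioate | COC(=O)C(C)(CC=C(C)C)C(=O)OC | intermediate
10 | (2R)-2-(methoxycarbonyl)-2,5-dimethylhex-4-enoic acid | OC(=O)[C@@](C)(CC=C(C)C)C(=O)OC | intermediate
11 | 5-methylhexane-2,4-dione | CC(=O)CC(=O)C(C)C | starting material
12 | methyl (2R)-2-(1H-imidazole-1-carbonyl)-2,5-dimethylhex-4-enoate | O=C(n1ccnc1)[C@@](C)(CC=C(C)C)C(=O)OC | intermediate
13 | methyl (2R)-2,8-dimethyl-2-(3-methylbut-2-en-1-yl)-3,5,7-trioxononanoate | CC(C)C(=O)CC(=O)CC(=O)[C@@](C)(CC=C(C)C)C(=O)OC | intermediate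
14 | (6R)-3,5-dihydroxy-6-methyl-6-(3-methylbut-2-en-1-yl)-2-(2-methylpropanoyl)cyclohexa-2,4-dien-1-one | CC(C)C(=O)C1=C(O)C=C(O)[C@@](C)(CC=C(C)C)C1=O | intermediate
15 | Knoevenagel alkylidene adduct of 6 and 14 (ring CH of 14 doubly bonded to the former formyl carbon; stereocentres as in 16, alkene geometry open) | C=C(C)[C@@H]1CC[C@@](C)(O)[C@H]1C=C1C(=O)[C@@](C)(CC=C(C)C)C(=O)C(C(=O)C(C)C)=C1O | intermediate
16 | (6R)-3,5-dihydroxy-4-{[(1S,2R,5R)-2-hydroxy-2-methyl-5-(prop-1-en-2-yl)cyclopentyl]methyl}-6-methyl-6-(3-methylbut-2-en-1-yl)-2-(2-methylpropanoyl)cyclohexa-2,4-dien-1-one | C=C(C)[C@@H]1CC[C@@](C)(O)[C@H]1CC1=C(O)[C@@](C)(CC=C(C)C)C(=O)C(C(=O)C(C)C)=C1O | target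

Total step count: 7. Longest linear sequence: 5 steps (steps 3, 4, 5, 6 and 7); the terpene branch (steps 1 and 2) joins at step 7.

Steps most likely to fail

Step 2. The aldol may lose water to the conjugated cyclopentene aldehyde, or the two new centres may not settle on one diastereomer. The fallback accepts the dehydration and restores the hydroxyl afterwards.
- Setting out from 3, piperidine and acetic acid in toluene at 80 °C should condense it, through the same C–C bond, to (5S)-2-methyl-5-(prop-1-en-2-yl)cyclopent-1-ene-1-carbaldehyde F1.
- Alkaline hydrogen peroxide in methanol at 0 °C (Weitz–Scheffer epoxidation, which leaves the isopropenyl group alone) should add oxygen on the face away from the isopropenyl group to give (1S,2S,5R)-5-methyl-2-(prop-1-en-2-yl)-6-oxabicyclo[3.1.0]hexane-1-carbaldehyde F2.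
- Reductive cleavage of the Cα–O bond with sodium phenylseleno(triethoxy)borate (from diphenyl diselenide and NaBH4, no hydride in excess) and acetic acid in ethanol at 0 °C should give the β-hydroxy aldehyde. The hydroxyl then lies trans to isopropenyl, and C1 is protonated or equilibrated to the trans arrangement. The route is rejoined at 6.

Step 4. The enzyme may discriminate the two enantiotopic ester groups incompletely or in the opposite sense. The fallback is a classical resolution.
- Setting out from 9, one equivalent of KOH in aqueous methanol at rt should give racemic 2-(methoxycarbonyl)-2,5-dimethylhex-4-enoic acid F3.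
- Crystallisation with 1-phenylethylamine, using the enantiomer that gives the less soluble salt of the R acid, should give 1-phenylethylammonium (2R)-2-(methoxycarbonyl)-2,5-dimethylhex-4-enoate F4.
- Dilute HCl liberates the acid, and the route is rejoined at 10.

Step 7. Under the amine catalyst the hydroxy aldehyde may open by retro-aldol or eliminate water faster than the α-branched formyl group condenses. The fallback masks the hydroxyl.
- Setting out from 6, TESOTf and 2,6-lutidine in CH2Cl2 at −78 °C should give (1S,2R,5R)-2-methyl-5-(prop-1-en-2-yl)-2-[(triethylsilyl)oxy]cyclopentane-1-carbaldehyde F5, which cannot undergo retro-aldol.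
- The same proline/Hantzsch ester coupling with 14 should give (6R)-3,5-dihydroxy-6-methyl-6-(3-methylbut-2-en-1-yl)-2-(2-methylpropanoyl)-4-({(1S,2R,5R)-2-methyl-5-(prop-1-en-2-yl)-2-[(triethylsilyl)oxy]cyclopentyl}methyl)cyclohexa-2,4-dien-1-one F6.
- HF·pyridine in THF at 0 °C removes the silyl group, and the route ends at 16.

Further compounds
F1 | step 2 | (5S)-2-methyl-5-(prop-1-en-2-yl)cyclopent-1-ene-1-carbaldehyde | C=C(C)[C@@H]1CCC(C)=C1C=O
F2 | step 2 | (1S,2S,5R)-5-methyl-2-(prop-1-en-2-yl)-6-oxabicyclo[3.1.0]hexane-1-carbaldehyde | C=C(C)[C@@H]1CC[C@@]2(C)O[C@@]12C=O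
F3 | step 4 | racemic 2-(methoxycarbonyl)-2,5-dimethylhex-4-enoic acid | OC(=O)C(C)(CC=C(C)C)C(=O)OC
F4 | step 4 | 1-phenylethylammonium (2R)-2-(methoxycarbonyl)-2,5-dimethylhex-4-enoate (one enantiomer of the amine, whose configuration the SMILES omits) | CC([NH3+])c1ccccc1.[O-]C(=O)[C@@](C)(CC=C(C)C)C(=O)OC
F5 | step 7 | (1S,2R,5R)-2-methyl-5-(prop-1-en-2-yl)-2-[(triethylsilyl)oxy]cyclopentane-1-carbaldehyde | C=C(C)[C@@H]1CC[C@@](C)(O[Si](CC)(CC)CC)[C@H]1C=O
F6 | step 7 | (6R)-3,5-dihydroxy-6-methyl-6-(3-methylbut-2-en-1-yl)-2-(2-methylpropanoyl)-4-({(1S,2R,5R)-2-methyl-5-(prop-1-en-2-yl)-2-[(triethylsilyl)oxy]cyclopentyl}methyl)cyclohexa-2,4-dien-1-one | C=C(C)[C@@H]1CC[C@@](C)(O[Si](CC)(CC)CC)[C@H]1CC1=C(O)[C@@](C)(CC=C(C)C)C(=O)C(C(=O)C(C)C)=C1O
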